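Read the step Ja ⇌ Jb by itself first, and carry one quantity from it: the relaxation constant λ, the rate at which the gap between Jb and its plateau x closes. From a flask without Jb, Jb is then x times one minus e^(−λt).

| setting | Tuesday's | Friday's | Monday's | teal | ochre | grey | green | amber | blue |
|---|---|---|---|---|---|---|---|---|---|
| Ja | 0.14 M | 0.68 M | 0.40 M | 0.40 M | 0.60 M | 0.10 M | 0.40 M | 0.40 M | 0.40 M |
| Je | 1.6 mM (in portions, 2) | 1.6 mM (in portions, 2) | 1.7 mM (in portions, 2) | 1.6 mM (in portions, 2) | 1.6 mM (in portions, 2) | 3.0 mM (in portions, 2) | 0.80 mM (in portions, 2) | 0.80 mM (in portions, 2) | 1.6 mM (in portions, 2) |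
| temperature | 15 °C | 59 °C | 15 °C | 5 °C | 75 °C | 35 °C | 65 °C | −5 °C | 35 °C |
| remark | run made earlier; portions every 50 s | run made earlier; portions every 50 s | run made earlier; portions every 50 s | the portions of Je follow each other after 15 s, the first at the start | the portions of Je follow each other after 80 s, the first at the start | the portions of Je follow each other after 50 s, the first at the start | the portions of Je follow each other after 50 s, the first at the start | the portions of Je follow each other after 50 s, the first at the start | the portions of Je follow each other after 50 s, the first at the start |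
| time |  |  |  | 8.0 min | 8.0 min | 8.0 min | 8.0 min | 8.0 min | 8.0 min |

| Tuesday's: time / min | Tuesday's: Jb / % | Friday's: time / s | Friday's: Jb / % | Monday's: time / min | Monday's: Jb / % |
|---|---|---|---|---|---|
| 1.00 | 6.9 | 12.0 | 70.5 | 4.00 | 23.8 |
| 2.50 | 16.6 | 40.0 | 71.3 | 8.00 | 36.0 |
| 6.00 | 30.4 | 80.0 | 65.3 | 10.0 | 37.8 |
| 15.0 | 45.3 | 120 | 62.4 | 15.0 | 46.3 |

(scatter of a reading: 1 percentage point)

- ranking by amount of Jb, in percent of the Ja charged, from high to low, at 8.0 min (teal / ochre / grey / green / amber / blue)
- the amount of Jb, in percent of the Ja charged of the flask you put first, at 8.0 min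
- the amount of Jb, in percent of the Ja charged of the flask you put last, at 8.0 min

I get λ in two ways at 15 °C. In Monday's run the reading at 8.00 min is twice the time of the one at 4.00 min, so their ratio is one plus e^(−λt) at the shorter time. From 23.8% and 36.0% I obtain λ = 0.167 min⁻¹ and x = 48.8%. Their product, the starting slope, is the forward constant 0.0816 min⁻¹.

The second way takes that slope straight from Tuesday's run, which has less Ja: 16.6% in 2.50 min gives 0.0664 min⁻¹. The two part, and the straight chord is the one that cheats. It stands lower because it treats the curve as a line, though λt is already 0.418 there. With the bend put back, Tuesday's Jb gives 0.0812 min⁻¹, which agrees with Monday's value, so I trust λ.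

Friday's run at 59 °C already reads 70.5% at 12.0 s, level with its next reading within the scatter. If a hundredth of the gap was left then, λ there is about 23.0 min⁻¹. Set against Monday's λ, this gives an activation energy of 89.1 kJ mol⁻¹. Carried down to −5 °C, amber's relaxation constant is 0.01043 min⁻¹. Keeping Monday's x, which is a rough step, I reckon amber at 3.91%.

The forecast gives green > ochre > blue > grey > teal > amber, with 67% at the top and 3.7% at the bottom, on the ground that “Hot flasks therefore equilibrate fast and lose little”. Its low figure stands a little under mine.

The flasks give ochre > green > blue > grey > teal > amber, with 62.8% at the top and 3.67% at the bottom. Ochre and green have changed places, and amber stands at the forecast's figure.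

    Ja ⇌ Jb (K = 1.80, k = 0.0161 s⁻¹, Ea = 91.0 kJ mol⁻¹, ΔH = 18.0 kJ mol⁻¹)
    Je → Jf (k = 1.20 × 10⁻⁴ s⁻¹, Ea = 98.0 kJ mol⁻¹)
    Jb + Je ⇌ Jc + Je, rate k3*[Je]*[Jb] forward; the back reaction follows from the equilibrium constant (K = 0.880, k = 0.522 M⁻¹ s⁻¹, Ea = 65.0 kJ mol⁻¹, ΔH = −25.0 kJ mol⁻¹)
    Jc + Je ⇌ Jd + Je, rate k4*[Je]*[Jc] forward; the back reaction follows from the equilibrium constant (K = 1.02, k = 0.431 M⁻¹ s⁻¹, Ea = 36.0 kJ mol⁻¹, ΔH = −7.00 kJ mol⁻¹)
    (constants at 35 °C)

Amber's relaxation half-life of 55.5 min is long against 8.0 min, and 96% of its Ja is still there at that time. That half-life means λ = 0.01248 min⁻¹, higher than the 0.0104 min⁻¹ I carried. I take amber's 3.67% and stretch the curve to 30 min, multiplying by the ratio of the two values of one minus e^(−λt). The carried λ gives 12.3%, and the λ of the half-life gives 12.1%. Amber left until 30 min holds 12.0% Jb.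

The readings are calculated from invented constants; scatter was added.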